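**Plan**
- Retrosynthesis first removes the three MOM ethers and the C3–O bond of the 3-hydroxyl, then cuts ring C at C4a–C4, C4–C3 and O1–C2.
- This cut is possible because C4 is a single carbonyl carbon between C4a of ring A and the C3=C2–aryl unit, and O1 sits on C8a, ortho to C4a. Ring C is therefore an ortho-iodophenol (ring A), carbon monoxide and the ring B arylacetylene.
- Forward, the ring A iodophenol comes from phloroglucinol in 4 steps; the 1,1-dimethylallyl group arises by Claisen rearrangement of an O-prenyl ether, with iodine blocking the other ortho carbon.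
- The ring B alkyne comes from 6-bromoveratraldehyde in 7 steps: dimethylchromane ring by Claisen rearrangement and acid cyclisation, prenyl group by Stille coupling at the bromide, alkyne by Ohira–Bestmann homologation.
- The carbonylative annulation then joins the two fragments and closes ring C as the last ring; 3-hydroxylation and MOM removal finish the route.
- The target has no stereocentre and no stereogenic double bond, so every selectivity question is regiochemical.

Key step: step 12

Remark: 6-bromoveratraldehyde, tributyl(3-methylbut-2-en-1-yl)stannane, the Ohira–Bestmann reagent and LiN(i-Pr)2 solution are assumed to be purchased. Enaminone 22 is drawn as the E isomer, but its geometry has no consequence.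

**Ring A**

Step 1
Reactants: 1 phloroglucinol
Product: 2 3,5-bis(methoxymethoxy)phenol
Conditions: MOMCl (2.0 equiv), i-Pr2NEt, DMF, 0 °C to rt
Reagents that add atoms: chloromethyl methyl ether, COCCl
Why: O-alkylation of phenoxide with MOMCl (MOM ether formation) should give the bis-ether as the main component of a statistical mixture, from which the mono- and tris-ethers are separated and recycled.

Step 2
Reactants: 2 3,5-bis(methoxymethoxy)phenol
Product: 3 2-iodo-3,5-bis(methoxymethoxy)phenol
Conditions: NIS (1.0 equiv), CH2Cl2, −20 to 0 °C, dark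
Reagents that add atoms: N-iodosuccinimide, O=C1CCC(=O)N1I
Why: Electrophilic aromatic iodination is expected mainly ortho to the free hydroxyl (two equivalent sites, each para to an OMOM group) and less at the carbon flanked by two OMOM groups, the minor para isomer being removed by chromatography.

Step 3
Reactants: 3 2-iodo-3,5-bis(methoxymethoxy)phenol, 4 prenyl bromide (1-bromo-3-methylbut-2-ene)
Product: 5 2-iodo-1,5-bis(methoxymethoxy)-3-[(3-methylbut-2-en-1-yl)oxy]benzene
Conditions: K2CO3, acetone, 56 °C
Reagents that add atoms: none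
Why: Williamson ether synthesis with a primary allylic bromide and a potassium phenoxide in acetone should give O-alkylation.

Step 4
Reactants: 5 2-iodo-1,5-bis(methoxymethoxy)-3-[(3-methylbut-2-en-1-yl)oxy]benzene
Product: 7 2-iodo-3,5-bis(methoxymethoxy)-6-(2-methylbut-3-en-2-yl)phenol, via Claisen dienone 6 (not isolated)
Conditions: PhNEt2, 170 °C, argon, dark
Reagents that add atoms: none
Why: Aromatic Claisen rearrangement delivers the allyl unit with allylic inversion to the only free ortho carbon (iodine occupies the other), dienone 6 enolises to the phenol, and the basic solvent suppresses ionisation of the ether and acid-catalysed cyclisation of the product.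

**Ring B**

Step 5
Reactants: 8 6-bromoveratraldehyde (2-bromo-4,5-dimethoxybenzaldehyde)
Product: 9 2-bromo-4,5-dihydroxybenzaldehyde
Conditions: BBr3 (3 equiv), CH2Cl2, −78 °C to rt; H2O
Reagents that add atoms: none
Why: BBr3 cleavage of aryl methyl ethers (borate formation, bromide attack at methyl) leaves the aldehyde and the aryl bromide untouched.

Step 6
Reactants: 9 2-bromo-4,5-dihydroxybenzaldehyde, 10 3-chloro-3-methylbut-1-yne
Product: 11 2-bromo-5-hydroxy-4-[(2-methylbut-3-yn-2-yl)oxy]benzaldehyde
Conditions: DBU (1.1 equiv), CuCl2·2H2O (1 mol%), MeCN, 0 °C to rt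
Reagents that add atoms: none
Why: Copper-catalysed O-propargylation of a phenol with a tertiary propargylic chloride should occur at the 4-hydroxyl, which is para to the formyl group and so the more acidic one, its phenoxide being the only one formed with one equivalent of base.

Step 7
Reactants: 11 2-bromo-5-hydroxy-4-[(2-methylbut-3-yn-2-yl)oxy]benzaldehyde
Product: 12 2-bromo-5-hydroxy-4-[(2-methylbut-3-en-2-yl)oxy]benzaldehyde
Conditions: H2 (1 atm), Pd/CaCO3 poisoned with Pb(OAc)2 (Lindlar catalyst), quinoline, EtOAc, rt
Reagents that add atoms: none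
Why: Lindlar semi-hydrogenation stops at the terminal alkene and the poisoned catalyst should spare the aryl bromide and the aldehyde.

Step 8
Reactants: 12 2-bromo-5-hydroxy-4-[(2-methylbut-3-en-2-yl)oxy]benzaldehyde
Product: 15 5-bromo-8-hydroxy-2,2-dimethylchromane-6-carbaldehyde, via Claisen dienone 13 (not isolated), via ortho-prenylcatechol 14 (not isolated)
Conditions: xylene, 130 °C; then Amberlyst 15 (sulfonic acid resin), 80 °C
Reagents that add atoms: none
Why: Aromatic Claisen rearrangement of the 1,1-dimethylallyl ether can only reach C3 (the other ortho carbon bears the hydroxyl) and gives prenylcatechol 14, whose olefin is then protonated to the tertiary cation and trapped by the adjacent 4-hydroxyl, the only one within reach, in an acid-catalysed Markovnikov hydroalkoxylation that forms the six-membered 2,2-dimethylchromane ring.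

Step 9
Reactants: 15 5-bromo-8-hydroxy-2,2-dimethylchromane-6-carbaldehyde
Product: 16 5-bromo-8-(methoxymethoxy)-2,2-dimethylchromane-6-carbaldehyde
Conditions: MOMCl, i-Pr2NEt, CH2Cl2, 0 °C to rt
Reagents that add atoms: chloromethyl methyl ether, COCCl
Why: MOM ether formation at the single phenol gives ring B the same protecting group as ring A, so that one final operation removes all three.

Step 10
Reactants: 16 5-bromo-8-(methoxymethoxy)-2,2-dimethylchromane-6-carbaldehyde, 17 tributyl(3-methylbut-2-en-1-yl)stannane
Product: 18 8-(methoxymethoxy)-2,2-dimethyl-5-(3-methylbut-2-en-1-yl)chromane-6-carbaldehyde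
Conditions: Pd(PPh3)4 (5 mol%), DMF, 100 °C
Reagents that add atoms: none
Why: Stille cross-coupling, in which oxidative addition is helped by the ortho-formyl group and C–C bond formation is expected at the unsubstituted allyl terminus to give the linear prenyl arene, while the neutral conditions leave the aldehyde and the MOM ether intact.

Step 11
Reactants: 18 8-(methoxymethoxy)-2,2-dimethyl-5-(3-methylbut-2-en-1-yl)chromane-6-carbaldehyde
Product: 19 6-ethynyl-8-(methoxymethoxy)-2,2-dimethyl-5-(3-methylbut-2-en-1-yl)chromane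
Conditions: dimethyl (1-diazo-2-oxopropyl)phosphonate, K2CO3, MeOH, 0 °C to rt
Reagents that add atoms: dimethyl (1-diazo-2-oxopropyl)phosphonate (Ohira–Bestmann reagent), CC(=O)C(=[N+]=[N-])P(=O)(OC)OC
Why: Seyferth–Gilbert homologation in the Ohira–Bestmann variant converts the aldehyde into the terminal alkyne under mildly basic conditions that the prenyl group and the MOM ether tolerate.

**Assembly**

Step 12
Reactants: 7 2-iodo-3,5-bis(methoxymethoxy)-6-(2-methylbut-3-en-2-yl)phenol, 19 6-ethynyl-8-(methoxymethoxy)-2,2-dimethyl-5-(3-methylbut-2-en-1-yl)chromane, 20 carbon monoxide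
Product: 23 5,7-bis(methoxymethoxy)-2-[8-(methoxymethoxy)-2,2-dimethyl-5-(3-methylbut-2-en-1-yl)chroman-6-yl]-8-(2-methylbut-3-en-2-yl)-4H-chromen-4-one, via ynone 21 (not isolated), via enaminone 22 (not isolated)
Conditions: PdCl2(PPh3)2 (5 mol%), CO (20 atm), Et2NH, 120 °C
Reagents that add atoms: diethylamine, CCNCC (supplies the amino group of intermediate 22 only and is released on ring closure; no reagent atoms remain in 23)
Why: Zerovalent palladium formed from PdCl2(PPh3)2 inserts into the C–I bond of 7, CO inserts to give an aroylpalladium iodide, and coupling with the terminal alkyne 19 gives ynone 21, forming C4a–C4 and C4–C3. Diethylamine adds reversibly to 21 to give enaminone 22, and the free phenol on C8a attacks the amine-bearing carbon (the later C2) with loss of diethylamine, an addition–elimination that forms O1–C2 and closes ring C in the 6-endo mode. The closest known reaction type is the palladium-catalysed carbonylative annulation of 2-iodophenols with terminal arylacetylenes to flavones in a secondary amine. No stereocentre is formed. The step needs six-membered (flavone) rather than five-membered (aurone) closure, which the enaminone pathway secures by moving the electrophilic site to C2, and it needs the alkyne to react in preference to the three isolated olefins, which the much faster reaction of terminal alkynes with aroylpalladium species secures. The 8-substitution pattern is fixed because the only free hydroxyl of 7 lies between the iodine-bearing carbon and the carbon carrying the 1,1-dimethylallyl group.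

Step 13
Reactants: 23 5,7-bis(methoxymethoxy)-2-[8-(methoxymethoxy)-2,2-dimethyl-5-(3-methylbut-2-en-1-yl)chroman-6-yl]-8-(2-methylbut-3-en-2-yl)-4H-chromen-4-one
Product: 26 3-hydroxy-5,7-bis(methoxymethoxy)-2-[8-(methoxymethoxy)-2,2-dimethyl-5-(3-methylbut-2-en-1-yl)chroman-6-yl]-8-(2-methylbut-3-en-2-yl)-4H-chromen-4-one, via 3-lithioflavone 24 (not isolated), via flavone-3-boronate 25 (not isolated)
Conditions: LiN(i-Pr)2 (LDA), THF, −78 °C; B(OMe)3, −78 to 0 °C; 30% aq. H2O2, 0 °C
Reagents that add atoms: hydrogen peroxide, OO (oxygen of the 3-hydroxyl); for the intermediates only: LiN(i-Pr)2, CC(C)N([Li])C(C)C (lithium of 24) and trimethyl borate, COB(OC)OC (boron and methoxy groups of 25)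
Why: Deprotonation of the flavone C3–H (alpha to the carbonyl, the kinetically most acidic site at −78 °C), borylation and boronate oxidation with 1,2-shift from boron to oxygen give the flavonol, and the weakly alkaline hydrogen peroxide should not epoxidise the isolated olefins.

Step 14
Reactants: 26 3-hydroxy-5,7-bis(methoxymethoxy)-2-[8-(methoxymethoxy)-2,2-dimethyl-5-(3-methylbut-2-en-1-yl)chroman-6-yl]-8-(2-methylbut-3-en-2-yl)-4H-chromen-4-one
Product: 27 Broussoflavonol E
Conditions: 3 M aq. HCl, MeOH, 45 °C
Reagents that add atoms: none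
Why: Acid-catalysed acetal exchange with methanol removes the three aryl MOM ethers, and at this mild acidity the ring B prenyl group (no ortho hydroxyl) and the 1,1-dimethylallyl group (protonation would give only a secondary cation) should survive.

**Compound list**
1 | phloroglucinol | Oc1cc(O)cc(O)c1 | starting material
2 | 3,5-bis(methoxymethoxy)phenol | COCOc1cc(O)cc(OCOC)c1 | intermediate
3 | 2-iodo-3,5-bis(methoxymethoxy)phenol | COCOc1cc(O)c(I)c(OCOC)c1 | intermediate
4 | prenyl bromide (1-bromo-3-methylbut-2-ene) | CC(C)=CCBr | starting material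
5 | 2-iodo-1,5-bis(methoxymethoxy)-3-[(3-methylbut-2-en-1-yl)oxy]benzene | COCOc1cc(OCC=C(C)C)c(I)c(OCOC)c1 | intermediate
6 | 2-iodo-3,5-bis(methoxymethoxy)-6-(2-methylbut-3-en-2-yl)cyclohexa-2,4-dien-1-one (Claisen dienone, racemic) | O=C1C(I)=C(OCOC)C=C(OCOC)C1C(C)(C)C=C | intermediate
7 | 2-iodo-3,5-bis(methoxymethoxy)-6-(2-methylbut-3-en-2-yl)phenol (ring A iodophenol) | C=CC(C)(C)c1c(O)c(I)c(OCOC)cc1OCOC | intermediate
8 | 6-bromoveratraldehyde (2-bromo-4,5-dimethoxybenzaldehyde) | COc1cc(Br)c(C=O)cc1OC | starting material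
9 | 2-bromo-4,5-dihydroxybenzaldehyde | O=Cc1cc(O)c(O)cc1Br | intermediate
10 | 3-chloro-3-methylbut-1-yne | C#CC(C)(C)Cl | starting material
11 | 2-bromo-5-hydroxy-4-[(2-methylbut-3-yn-2-yl)oxy]benzaldehyde | O=Cc1cc(O)c(OC(C)(C)C#C)cc1Br | intermediate
12 | 2-bromo-5-hydroxy-4-[(2-methylbut-3-en-2-yl)oxy]benzaldehyde | O=Cc1cc(O)c(OC(C)(C)C=C)cc1Br | intermediate
13 | 2-bromo-5-hydroxy-3-(3-methylbut-2-en-1-yl)-4-oxocyclohexa-1,5-diene-1-carbaldehyde (Claisen dienone, racemic) | O=CC1=C(Br)C(CC=C(C)C)C(=O)C(O)=C1 | intermediate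
14 | 2-bromo-4,5-dihydroxy-3-(3-methylbut-2-en-1-yl)benzaldehyde | O=Cc1cc(O)c(O)c(CC=C(C)C)c1Br | intermediate
15 | 5-bromo-8-hydroxy-2,2-dimethylchromane-6-carbaldehyde | O=Cc1cc(O)c2OC(C)(C)CCc2c1Br | intermediate
16 | 5-bromo-8-(methoxymethoxy)-2,2-dimethylchromane-6-carbaldehyde | O=Cc1cc(OCOC)c2OC(C)(C)CCc2c1Br | intermediate
17 | tributyl(3-methylbut-2-en-1-yl)stannane | CCCC[Sn](CCCC)(CCCC)CC=C(C)C | starting material
18 | 8-(methoxymethoxy)-2,2-dimethyl-5-(3-methylbut-2-en-1-yl)chromane-6-carbaldehyde | O=Cc1cc(OCOC)c2OC(C)(C)CCc2c1CC=C(C)C | intermediate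
19 | 6-ethynyl-8-(methoxymethoxy)-2,2-dimethyl-5-(3-methylbut-2-en-1-yl)chromane (ring B alkyne) | C#Cc1cc(OCOC)c2OC(C)(C)CCc2c1CC=C(C)C | intermediate
20 | carbon monoxide | [C-]#[O+] | starting material
21 | 1-[2-hydroxy-4,6-bis(methoxymethoxy)-3-(2-methylbut-3-en-2-yl)phenyl]-3-[8-(methoxymethoxy)-2,2-dimethyl-5-(3-methylbut-2-en-1-yl)chroman-6-yl]prop-2-yn-1-one (ynone) | C=CC(C)(C)c1c(O)c(C(=O)C#Cc2cc(OCOC)c3OC(C)(C)CCc3c2CC=C(C)C)c(OCOC)cc1OCOC | intermediate
22 | (E)-3-(diethylamino)-1-[2-hydroxy-4,6-bis(methoxymethoxy)-3-(2-methylbut-3-en-2-yl)phenyl]-3-[8-(methoxymethoxy)-2,2-dimethyl-5-(3-methylbut-2-en-1-yl)chroman-6-yl]prop-2-en-1-one (enaminone) | C=CC(C)(C)c1c(O)c(C(=O)/C=C(\c2cc(OCOC)c3OC(C)(C)CCc3c2CC=C(C)C)N(CC)CC)c(OCOC)cc1OCOC | intermediate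
23 | 5,7-bis(methoxymethoxy)-2-[8-(methoxymethoxy)-2,2-dimethyl-5-(3-methylbut-2-en-1-yl)chroman-6-yl]-8-(2-methylbut-3-en-2-yl)-4H-chromen-4-one (tris-MOM flavone) | C=CC(C)(C)c1c(OCOC)cc(OCOC)c2c(=O)cc(-c3cc(OCOC)c4c(c3CC=C(C)C)CCC(C)(C)O4)oc12 | intermediate
24 | 3-lithio derivative of flavone 23 | C=CC(C)(C)c1c(OCOC)cc(OCOC)c2c(=O)c([Li])c(-c3cc(OCOC)c4c(c3CC=C(C)C)CCC(C)(C)O4)oc12 | intermediate
25 | dimethyl boronate of flavone 23 at C3 | C=CC(C)(C)c1c(OCOC)cc(OCOC)c2c(=O)c(B(OC)OC)c(-c3cc(OCOC)c4c(c3CC=C(C)C)CCC(C)(C)O4)oc12 | intermediate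
26 | 3-hydroxy-5,7-bis(methoxymethoxy)-2-[8-(methoxymethoxy)-2,2-dimethyl-5-(3-methylbut-2-en-1-yl)chroman-6-yl]-8-(2-methylbut-3-en-2-yl)-4H-chromen-4-one | C=CC(C)(C)c1c(OCOC)cc(OCOC)c2c(=O)c(O)c(-c3cc(OCOC)c4c(c3CC=C(C)C)CCC(C)(C)O4)oc12 | intermediate
27 | Broussoflavonol E | C=CC(C)(C)c1c(O)cc(O)c2c(=O)c(O)c(-c3cc(O)c4c(c3CC=C(C)C)CCC(C)(C)O4)oc12 | target

**Step count**
Total: 14 steps. Longest linear sequence: 10 steps (8 to 27, steps 5–11 then 12–14); the ring A branch contributes steps 1–4.

**Steps most likely to fail, with fallbacks**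

Step 12. The aroylpalladium intermediate may be captured by diethylamine to give an amide. Coupling may also occur without CO insertion and end in a benzofuran, or the two ortho-substituted partners may couple too slowly at the temperature the ring closure needs. The fallback sets out from 7 and 19 and returns at 23; it separates the coupling from the ring closure.
- Phenol 7 is acetylated (Ac2O, pyridine, DMAP) to 2-iodo-3,5-bis(methoxymethoxy)-6-(2-methylbut-3-en-2-yl)phenyl acetate F1.
- F1, 19 and CO (1 atm) are coupled with PdCl2(PPh3)2 and Et3N in THF at 40 °C (copper-free carbonylative Sonogashira coupling). With neither a free phenol nor a nucleophilic amine present, the ynone acetate 2-{3-[8-(methoxymethoxy)-2,2-dimethyl-5-(3-methylbut-2-en-1-yl)chroman-6-yl]prop-2-ynoyl}-3,5-bis(methoxymethoxy)-6-(2-methylbut-3-en-2-yl)phenyl acetate F2 should be isolable.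
- F2 is treated with Et2NH and DBU in DMF at 40 °C. Aminolysis of the acetate and amine addition should lead through 21 and 22 to flavone 23.

Step 4. At 170 °C the C–I bond may be lost, the ether may ionise with loss of the prenyl group, or the product phenol may react further (cyclisation onto the vinyl group, abnormal Claisen rearrangement). The fallback sets out from 2 and returns at 7; it places the thermal step before iodine is on the ring.
- Phenol 2 is O-alkylated with 4 (K2CO3, acetone) to 1,3-bis(methoxymethoxy)-5-[(3-methylbut-2-en-1-yl)oxy]benzene F3.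
- Heating F3 in PhNEt2 should give, through the dienone 3,5-bis(methoxymethoxy)-6-(2-methylbut-3-en-2-yl)cyclohexa-2,4-dien-1-one F4, the phenol 3,5-bis(methoxymethoxy)-2-(2-methylbut-3-en-2-yl)phenol F5; both ortho carbons are equivalent.
- F5 is iodinated with NIS in CH2Cl2 at −20 °C at the remaining carbon ortho to the hydroxyl, which gives 7. The cost is that this iodination must distinguish the ortho carbon from the carbon between the two OMOM groups.

Step 10. The C–C bond may form at the substituted terminus of the prenyl unit and give the 1,1-dimethylallyl isomer, or coupling at the doubly ortho-substituted bromide may be slow enough for protodebromination to take over. The fallback sets out from 16 and returns at 18; it introduces an unsubstituted allyl group and builds the prenyl terminus afterwards.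
- Stille coupling of 16 with allyltributylstannane (Pd(PPh3)4, DMF, 90 °C) should give 5-allyl-8-(methoxymethoxy)-2,2-dimethylchromane-6-carbaldehyde F6, where the two allyl termini are identical.
- Olefin cross-metathesis of F6 with excess 2-methylbut-2-ene and the second-generation Grubbs catalyst RuCl2(=CHPh)(PCy3)(H2IMes) in CH2Cl2 at 40 °C should give 18.

**Further compounds**
F1 | step 12 | 2-iodo-3,5-bis(methoxymethoxy)-6-(2-methylbut-3-en-2-yl)phenyl acetate | C=CC(C)(C)c1c(OC(C)=O)c(I)c(OCOC)cc1OCOC
F2 | step 12 | 2-{3-[8-(methoxymethoxy)-2,2-dimethyl-5-(3-methylbut-2-en-1-yl)chroman-6-yl]prop-2-ynoyl}-3,5-bis(methoxymethoxy)-6-(2-methylbut-3-en-2-yl)phenyl acetate | C=CC(C)(C)c1c(OC(C)=O)c(C(=O)C#Cc2cc(OCOC)c3OC(C)(C)CCc3c2CC=C(C)C)c(OCOC)cc1OCOC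
F3 | step 4 | 1,3-bis(methoxymethoxy)-5-[(3-methylbut-2-en-1-yl)oxy]benzene | COCOc1cc(OCC=C(C)C)cc(OCOC)c1
F4 | step 4 | 3,5-bis(methoxymethoxy)-6-(2-methylbut-3-en-2-yl)cyclohexa-2,4-dien-1-one (racemic, not isolated) | O=C1C=C(OCOC)C=C(OCOC)C1C(C)(C)C=C
F5 | step 4 | 3,5-bis(methoxymethoxy)-2-(2-methylbut-3-en-2-yl)phenol | C=CC(C)(C)c1c(O)cc(OCOC)cc1OCOC
F6 | step 10 | 5-allyl-8-(methoxymethoxy)-2,2-dimethylchromane-6-carbaldehyde | O=Cc1cc(OCOC)c2OC(C)(C)CCc2c1CC=C
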